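**Retrosynthetic overview**
- The two esters are put on last (methacrylate on the primary allylic OH, acetate on C4–OH); the isobutenyl group comes from a C5 vinyl group by cross-metathesis with 2-methylbut-2-ene.
- The γ-lactone is the only ring and is formed late, by Pd-catalysed cyclocarbonylation of an enyne anti-diol: CO becomes C2, and syn addition across the alkyne gives the E-alkylidene.
- Key C4–C5 bond: a conjugated ynal (C4) plus a chiral (E)-γ-borylallyl-B(Ipc)2 reagent, which delivers C5 as an α-hydroxyallyl carbanion equivalent; both stereocentres are set in this one step.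
- The ynal comes from an 8-bromoneryl silyl ether, 1,3-dilithiopropyne and DMF; the bromide comes from nerol (silylation, SeO2 allylic oxidation, Appel bromination).

Assumption: allenylboronic acid pinacol ester, (+)-Ipc2BH (otherwise one operation from (−)-α-pinene and BH3·SMe2) and propyne are taken as purchased; the target is read as the (4S,5R)-trans lactone with E-alkylidene and a 2Z,6E side chain.

**Route**

Step 1
Reactants: 1 nerol
Product: 2 tert-butyl{[(2Z)-3,7-dimethylocta-2,6-dien-1-yl]oxy}dimethylsilane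
Conditions: TBSCl, imidazole, CH2Cl2, 0 °C to rt
Reagents that add atoms: tert-butyldimethylsilyl chloride CC(C)(C)[Si](C)(C)Cl
Why: Imidazole-promoted O-silylation of the primary allylic alcohol gives an ether that survives the organolithium, borane, palladium and ruthenium steps, and the 2Z alkene of nerol is carried through unchanged.

Step 2
Reactants: 2 neryl silyl ether
Product: 3 (2E,6Z)-8-[(tert-butyldimethylsilyl)oxy]-2,6-dimethylocta-2,6-dien-1-ol
Conditions: SeO2 (10 mol%), t-BuOOH, salicylic acid (10 mol%), CH2Cl2, rt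
Reagents that add atoms: tert-butyl hydroperoxide CC(C)(C)OO; selenium dioxide O=[Se]=O (catalytic oxygen carrier)
Why: Riley allylic oxidation (ene reaction then [2,3]-shift) attacks the E-methyl of the remote, more electron-rich trisubstituted alkene and gives the (E)-allylic alcohol, which fixes the later 6E geometry.

Step 3
Reactants: 3 allylic alcohol
Product: 4 {[(2Z,6E)-8-bromo-3,7-dimethylocta-2,6-dien-1-yl]oxy}(tert-butyl)dimethylsilane
Conditions: CBr4, PPh3, CH2Cl2, 0 °C
Reagents that add atoms: carbon tetrabromide BrC(Br)(Br)Br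
Why: Appel bromination converts the primary allylic alcohol to the bromide under neutral conditions by SN2 displacement, leaving both alkene geometries and the silyl ether intact.

Step 4
Reactants: 4 allylic bromide; 5 propyne
Product: 8 (6E,10Z)-12-[(tert-butyldimethylsilyl)oxy]-6,10-dimethyldodeca-6,10-dien-2-ynal, via 1,3-dilithiopropyne 6 (not isolated), via lithium acetylide 7 (not isolated)
Conditions: 5, n-BuLi (2 equiv), TMEDA, Et2O–hexane, −78 to 0 °C; 4, THF, −78 to −20 °C; DMF, −78 to 0 °C; reverse quench into aq. KH2PO4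
Reagents that add atoms: N,N-dimethylformamide CN(C)C=O
Why: 1,3-Dilithiopropyne alkylates at its sp3 carbon by SN2 on the primary allylic bromide (C3 homologation), and the lithium acetylide left over is formylated by DMF (Bouveault-type formylation) in the same flask.

Step 5
Reactants: 8 ynal; 9 allenylboronic acid pinacol ester; 10 (+)-diisopinocampheylborane (from (−)-α-pinene)
Product: 13 (3R,4S,9E,13Z)-15-[(tert-butyldimethylsilyl)oxy]-9,13-dimethylpentadeca-1,9,13-trien-5-yne-3,4-diol, via γ-borylallyl borane 11 (not isolated), via borinate adduct 12 (not isolated)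
Conditions: 9 (1.3 equiv), 10 (1.25 equiv), Et2O, 0 °C, 3 h; then 8, −78 °C, 4 h; then 3 M NaOH, 30% H2O2, 0 °C to rt
Reagents that add atoms: hydrogen peroxide OO
Why: Allene hydroboration gives the (E)-γ-borylallyl borane, a chiral α-hydroxyallyl carbanion equivalent, so that this Brown-type allylboration is formally a cross-pinacol of two carbonyl carbons in which the Ipc groups direct attack to the Re face of the ynal (4S), the E-geometry in the chair transition state gives the anti C3/C4 relationship (3R), and C–B oxidation with retention gives the diol.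

Step 6
Reactants: 13 enyne anti-diol
Product: 14 (3E,4S,5R)-3-[(4E,8Z)-10-[(tert-butyldimethylsilyl)oxy]-4,8-dimethyldeca-4,8-dien-1-ylidene]-5-ethenyl-4-hydroxyoxolan-2-one
Conditions: PdCl2 (5 mol%), PPh3 (10 mol%), SnCl2 (5 mol%), CO (7 atm), MeCN, 70 °C
Reagents that add atoms: carbon monoxide [C-]#[O+]
Why: In this Pd-catalysed cyclocarbonylation of a homopropargylic alcohol the alkoxycarbonyl–palladium formed at the vinyl carbinol oxygen adds syn and 5-exo-dig across the alkyne and protonolysis puts H cis to the carbonyl, so the lactone closes with the E-alkylidene while the propargylic hydroxyl (4-exo only) stays free and both stereocentres are untouched.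

Step 7
Reactants: 14 vinyl lactone
Product: 15 (3E,4S,5R)-3-[(4E,8Z)-10-[(tert-butyldimethylsilyl)oxy]-4,8-dimethyldeca-4,8-dien-1-ylidene]-4-hydroxy-5-(2-methylprop-1-en-1-yl)oxolan-2-one
Conditions: second-generation Hoveyda–Grubbs catalyst (5 mol%), 1,4-benzoquinone (10 mol%), 2-methylbut-2-ene/CH2Cl2 (1:1), 40 °C
Reagents that add atoms: 2-methylbut-2-ene CC=C(C)C
Why: Olefin cross-metathesis of the only monosubstituted alkene with excess 2-methylbut-2-ene installs the isobutenyl group, with the trisubstituted and conjugated alkenes as spectators and no stereocentre touched.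

Step 8
Reactants: 15 silyl ether
Product: 16 (3E,4S,5R)-4-hydroxy-3-[(4E,8Z)-10-hydroxy-4,8-dimethyldeca-4,8-dien-1-ylidene]-5-(2-methylprop-1-en-1-yl)oxolan-2-one
Conditions: HF·pyridine, pyridine, THF, 0 °C to rt
Reagents that add atoms: none
Why: Buffered fluoride desilylation frees the primary allylic alcohol without opening the lactone or disturbing the β-hydroxy alkylidene unit.

Step 9
Reactants: 16 diol lactone
Product: 18 (2Z,6E,10E)-10-[(4S,5R)-4-acetoxy-5-(2-methylprop-1-en-1-yl)-2-oxooxolan-3-ylidene]-3,7-dimethyldeca-2,6-dien-1-yl 2-methylprop-2-enoate, via primary methacrylate 17 (not isolated)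
Conditions: methacryloyl chloride (1.05 equiv), 2,4,6-collidine, CH2Cl2, −78 to −40 °C; then Ac2O, pyridine, 0 °C to rt
Reagents that add atoms: methacryloyl chloride C=C(C)C(Cl)=O; acetic anhydride CC(=O)OC(C)=O
Why: Chemoselective O-acylation: the acid chloride with a hindered base at low temperature takes the primary allylic alcohol, and the hindered secondary C4 alcohol is then acetylated in the same flask without a nucleophilic catalyst that could attack the allylic acetate.

**Compound list**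

1 | nerol, (2Z)-3,7-dimethylocta-2,6-dien-1-ol | CC(C)=CCC/C(C)=C\CO | starting material
2 | tert-butyl{[(2Z)-3,7-dimethylocta-2,6-dien-1-yl]oxy}dimethylsilane | CC(C)=CCC/C(C)=C\CO[Si](C)(C)C(C)(C)C | intermediate
3 | (2E,6Z)-8-[(tert-butyldimethylsilyl)oxy]-2,6-dimethylocta-2,6-dien-1-ol | OC/C(C)=C/CC/C(C)=C\CO[Si](C)(C)C(C)(C)C | intermediate
4 | {[(2Z,6E)-8-bromo-3,7-dimethylocta-2,6-dien-1-yl]oxy}(tert-butyl)dimethylsilane | BrC/C(C)=C/CC/C(C)=C\CO[Si](C)(C)C(C)(C)C | intermediate
5 | propyne | CC#C | starting material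
6 | 1,3-dilithiopropyne | [Li]CC#C[Li] | intermediate
7 | [(5E,9Z)-11-[(tert-butyldimethylsilyl)oxy]-5,9-dimethylundeca-5,9-dien-1-yn-1-yl]lithium | [Li]C#CCC/C(C)=C/CC/C(C)=C\CO[Si](C)(C)C(C)(C)C | intermediate
8 | (6E,10Z)-12-[(tert-butyldimethylsilyl)oxy]-6,10-dimethyldodeca-6,10-dien-2-ynal | O=CC#CCC/C(C)=C/CC/C(C)=C\CO[Si](C)(C)C(C)(C)C | intermediate
9 | allenylboronic acid pinacol ester, 4,4,5,5-tetramethyl-2-(propa-1,2-dien-1-yl)-1,3,2-dioxaborolane | C=C=CB1OC(C)(C)C(C)(C)O1 | starting material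
10 | (+)-diisopinocampheylborane, bis[(1S,2R,3S,5S)-2,6,6-trimethylbicyclo[3.1.1]heptan-3-yl]borane | B([C@H]1C[C@H]2C[C@@H]([C@@H]1C)C2(C)C)[C@H]1C[C@H]2C[C@@H]([C@@H]1C)C2(C)C | starting material
11 | [(2E)-3-(4,4,5,5-tetramethyl-1,3,2-dioxaborolan-2-yl)prop-2-en-1-yl]bis[(1S,2R,3S,5S)-isopinocampheyl]borane | C(/C=C/B1OC(C)(C)C(C)(C)O1)B([C@H]1C[C@H]2C[C@@H]([C@@H]1C)C2(C)C)[C@H]1C[C@H]2C[C@@H]([C@@H]1C)C2(C)C | intermediate
12 | (3R,4R,9E,13Z)-15-[(tert-butyldimethylsilyl)oxy]-9,13-dimethyl-3-(pinacolatoboryl)pentadeca-1,9,13-trien-5-yn-4-yl bis(isopinocampheyl)borinate (same spatial arrangement as 13) | C=C[C@@H](B1OC(C)(C)C(C)(C)O1)[C@@H](OB([C@H]1C[C@H]2C[C@@H]([C@@H]1C)C2(C)C)[C@H]1C[C@H]2C[C@@H]([C@@H]1C)C2(C)C)C#CCC/C(C)=C/CC/C(C)=C\CO[Si](C)(C)C(C)(C)C | intermediate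
13 | (3R,4S,9E,13Z)-15-[(tert-butyldimethylsilyl)oxy]-9,13-dimethylpentadeca-1,9,13-trien-5-yne-3,4-diol (anti) | C=C[C@@H](O)[C@@H](O)C#CCC/C(C)=C/CC/C(C)=C\CO[Si](C)(C)C(C)(C)C | intermediate
14 | (3E,4S,5R)-3-[(4E,8Z)-10-[(tert-butyldimethylsilyl)oxy]-4,8-dimethyldeca-4,8-dien-1-ylidene]-5-ethenyl-4-hydroxyoxolan-2-one | CC(C)(C)[Si](C)(C)OC/C=C(/C)CC/C=C(\C)CC/C=C1/C(=O)O[C@H](C=C)[C@H]1O | intermediate
15 | (3E,4S,5R)-3-[(4E,8Z)-10-[(tert-butyldimethylsilyl)oxy]-4,8-dimethyldeca-4,8-dien-1-ylidene]-4-hydroxy-5-(2-methylprop-1-en-1-yl)oxolan-2-one | CC(C)(C)[Si](C)(C)OC/C=C(/C)CC/C=C(\C)CC/C=C1/C(=O)O[C@H](C=C(C)C)[C@H]1O | intermediate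
16 | (3E,4S,5R)-4-hydroxy-3-[(4E,8Z)-10-hydroxy-4,8-dimethyldeca-4,8-dien-1-ylidene]-5-(2-methylprop-1-en-1-yl)oxolan-2-one | OC/C=C(/C)CC/C=C(\C)CC/C=C1/C(=O)O[C@H](C=C(C)C)[C@H]1O | intermediate
17 | (2Z,6E,10E)-10-[(4S,5R)-4-hydroxy-5-(2-methylprop-1-en-1-yl)-2-oxooxolan-3-ylidene]-3,7-dimethyldeca-2,6-dien-1-yl 2-methylprop-2-enoate | C=C(C)C(=O)OC/C=C(/C)CC/C=C(\C)CC/C=C1/C(=O)O[C@H](C=C(C)C)[C@H]1O | intermediate
18 | CNP0152230.1, (2Z,6E,10E)-10-[(4S,5R)-4-acetoxy-5-(2-methylprop-1-en-1-yl)-2-oxooxolan-3-ylidene]-3,7-dimethyldeca-2,6-dien-1-yl 2-methylprop-2-enoate | C=C(C)C(=O)OC/C=C(/C)CC/C=C(\C)CC/C=C1/C(=O)O[C@H](C=C(C)C)[C@H]1OC(C)=O | target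

**Step count and risks**

Total steps: 9. Longest linear sequence: 9 steps (nerol 1 to target 18); 5, 9 and 10 enter as purchased materials.

The three steps most likely to fail:

- **Step 6 (cyclocarbonylation).** The vinyl carbinol is an allylic alcohol that Pd/SnCl2 could ionise, and the free propargylic hydroxyl or the terminal alkene could interfere. The fallback sets out from diol 13 and builds the lactone stepwise. Mo(CO)3(CNtBu)3-catalysed syn-hydrostannation with Bu3SnH (THF, 55 °C) puts tin on the alkyne carbon next to the carbinol and gives (3R,4R,5E,9E,13Z)-15-[(tert-butyldimethylsilyl)oxy]-9,13-dimethyl-5-(tributylstannyl)pentadeca-1,5,9,13-tetraene-3,4-diol F1. Iodine (CH2Cl2, 0 °C) exchanges tin for iodine with retention to give the (5E)-5-iodo tetraene diol F2. Carbonylative lactonisation through the vinyl carbinol oxygen (Pd(PPh3)4, CO 1 atm, Et3N, THF, 50 °C) then comes back to lactone 14 with the same E-alkylidene.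

- **Step 5 (key allylboration).** A slender conjugated ynal may give lower facial selectivity than the aldehydes this reagent is known for. Adduct 12 is itself an allylboronate and could add to a second ynal. The ynal and the enyne diol must also survive the alkaline peroxide work-up. The fallback sets out from ynal 8 and uses a catalytic route to the same diol. Iridium-catalysed transfer-hydrogenative anti-(α-benzoyloxy)allylation is run with [Ir(cod)Cl]2, SEGPHOS, 4-cyano-3-nitrobenzoic acid, K3PO4, 3,3-bis(benzoyloxy)prop-1-ene and 2-propanol in THF at 70 °C. The ligand antipode is chosen, by Mosher analysis of the product, to give the (3R,4S) series. The product is (3R,4S,9E,13Z)-15-[(tert-butyldimethylsilyl)oxy]-4-hydroxy-9,13-dimethylpentadeca-1,9,13-trien-5-yn-3-yl benzoate F3. K2CO3 in MeOH removes the benzoate, whichever hydroxyl carries it after any migration, and comes back to diol 13.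

- **Step 4 (one-pot dianion homologation and formylation).** Alkylation at the acetylide end, SN2′ attack or double alkylation would lower the yield, and the ynal is sensitive to the amine released on work-up. The fallback sets out from bromide 4 and separates the operations. 3-Lithio-1-(trimethylsilyl)propyne (from 1-(trimethylsilyl)propyne and n-BuLi, THF, −78 °C) alkylates cleanly to give tert-butyl{[(2Z,6E)-3,7-dimethyl-11-(trimethylsilyl)undeca-2,6-dien-10-yn-1-yl]oxy}dimethylsilane F4. K2CO3 in MeOH removes the alkynyl silyl group to give tert-butyl{[(2Z,6E)-3,7-dimethylundeca-2,6-dien-10-yn-1-yl]oxy}dimethylsilane F5. n-BuLi then DMF, with reverse quench into aq. KH2PO4, comes back to ynal 8.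

Further compounds
F1 | step 6 | (3R,4R,5E,9E,13Z)-15-[(tert-butyldimethylsilyl)oxy]-9,13-dimethyl-5-(tributylstannyl)pentadeca-1,5,9,13-tetraene-3,4-diol | C=C[C@@H](O)[C@@H](O)/C(=C\CC/C(C)=C/CC/C(C)=C\CO[Si](C)(C)C(C)(C)C)[Sn](CCCC)(CCCC)CCCC
F2 | step 6 | (3R,4R,5E,9E,13Z)-15-[(tert-butyldimethylsilyl)oxy]-5-iodo-9,13-dimethylpentadeca-1,5,9,13-tetraene-3,4-diol | C=C[C@@H](O)[C@@H](O)/C(I)=C\CC/C(C)=C/CC/C(C)=C\CO[Si](C)(C)C(C)(C)C
F3 | step 5 | (3R,4S,9E,13Z)-15-[(tert-butyldimethylsilyl)oxy]-4-hydroxy-9,13-dimethylpentadeca-1,9,13-trien-5-yn-3-yl benzoate | C=C[C@@H](OC(=O)c1ccccc1)[C@@H](O)C#CCC/C(C)=C/CC/C(C)=C\CO[Si](C)(C)C(C)(C)C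
F4 | step 4 | tert-butyl{[(2Z,6E)-3,7-dimethyl-11-(trimethylsilyl)undeca-2,6-dien-10-yn-1-yl]oxy}dimethylsilane | C[Si](C)(C)C#CCC/C(C)=C/CC/C(C)=C\CO[Si](C)(C)C(C)(C)C
F5 | step 4 | tert-butyl{[(2Z,6E)-3,7-dimethylundeca-2,6-dien-10-yn-1-yl]oxy}dimethylsilane | C#CCC/C(C)=C/CC/C(C)=C\CO[Si](C)(C)C(C)(C)C
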